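**Retrosynthetic overview**

1. Numbering used below: carbocycle C5–C10 (C10 = quaternary carbon with methyl and vinyl C1=C2; C9 = CH2; C8 = C–O-acyl; C7 and C6 = lactone fusion carbons; C5 carries C4(=C3H2)C15H2OH); lactone C6–O–C12(=O)–C11(=C13H2)–C7.
2. Enabling feature: the oxygen-bearing ring carbon C8 and the ring carbon C5 that carries C4 are 1,4-related and flank the two-carbon unit C9–C10 with its 1,1-disubstituted C10. The carbocycle is therefore the [4+2] adduct of a 2-pyrone (ring O on C8, C2 carbonyl = C4, diene C5=C6–C7=C8) and methacrolein (C9=C10), forming C8–C9 and C5–C10.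
3. Later disconnections: C8–O ester by Mitsunobu inversion with the (R)-Roche acid; C15–OH from an allylsilane; lactone ring by carbonylative closure of a hydroxy enol triflate; C6–O and C7–H by conjugate borylation of a C7-acetyl enone; C7–C11 by Stille coupling at the C7 bromide; the C4 allylsilane and free C8–OH from the bridging lactone.
4. Ring order: carbocycle first (as a 2-oxabicyclo[2.2.2]octene, step 1), bridge opened in step 4, γ-lactone ring last (step 10).
5. Stereocontrol: C10, C5 and C8 from the catalysed cycloaddition; C6 and C7 relayed from C5 and C8; C8 inverted when the side chain is attached; the side-chain centre is bought.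

Key step: step 1

Remark: 3,5-dibromo-2H-pyran-2-one, methacrolein, methyl (R)-3-hydroxy-2-methylpropanoate, the oxazaborolidine precursor and all reagents are taken as commercially available.

Assumption: the face selection of the (R)-oxazaborolidinium catalyst in step 1 is taken from Corey's model for 2-substituted acroleins; should the antipodal adduct prevail, the (S)-catalyst would be used and nothing else changes.

**Route**

Step 1
Reactants: 1 3,5-dibromo-2H-pyran-2-one; 2 methacrolein
Product: 3 4,7-dibromo-5-methyl-3-oxo-2-oxabicyclo[2.2.2]oct-7-ene-5-carbaldehyde (formyl endo and anti to the O–C(=O) bridge)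
Conditions: 2 (3 equiv), (R)-3,3-diphenyl-1-(o-tolyl)tetrahydro-1H,3H-pyrrolo[1,2-c][1,3,2]oxazaborole (20 mol %) + HNTf2 (18 mol %), CH2Cl2, −40 to 0 °C
Reagents that add atoms: none
Why: Proposed new method: the triflimide-activated oxazaborolidine binds the formyl oxygen of s-trans methacrolein and lowers its LUMO, so the pyrone diene should add in a concerted, asynchronous normal-demand [4+2] in which the bond from pyrone C6 to the enal β-carbon (C8–C9) leads and the bond from pyrone C3 to the enal α-carbon (C5–C10) follows; the closest known reactions are the thermal cycloadditions of 3-bromo- and 3,5-dibromo-2-pyrone with acrolein and acrylates and the oxazaborolidinium-catalysed Diels–Alder reactions of 2-substituted acroleins with simple dienes. The carbocycle is closed by this suprafacial six-centre cycloaddition, which at the same time turns the pyrone O–C(=O) unit into a two-atom bridge, so that C8–O and C5–C4 are necessarily cis. The regiochemistry needed (formyl-bearing carbon next to the brominated bridgehead) is the one recorded for 3-bromo-2-pyrones with acceptor alkenes and is secured by the C3 bromine. The quaternary centre C10 should be set relative to the bridge by the endo rule (formyl under the diene, methyl toward the hydrogen-free O–C(=O) bridge, where it meets no steric penalty) and in the absolute sense by the catalyst, which shields one face of the bound enal; C5 and C8 follow from C10 through the rigid bicycle. The step needs endo and enantiofacial selectivity and a diene that tolerates the Lewis acid; the weakly basic lactone carbonyl and the two bromine atoms, which also make the pyrone a more reactive diene, are what the substrate offers for this.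

Step 2
Reactants: 3 the bicyclic aldehyde
Product: 4 4,7-dibromo-5-methyl-5-vinyl-2-oxabicyclo[2.2.2]oct-7-en-3-one
Conditions: Ph3PCH3Br (1.3 equiv), KOtBu (1.2 equiv), THF, 0 °C; then 3, −78 to 0 °C
Reagents that add atoms: methyltriphenylphosphonium bromide, C[P+](c1ccccc1)(c1ccccc1)c1ccccc1.[Br-]
Why: Wittig methylenation of the non-enolisable neopentyl aldehyde, which is far more electrophilic than the lactone, installs C1=C2 before the radical step so that the bridgehead radical never sits next to a migrating formyl group.

Step 3
Reactants: 4 the dibromo vinyl lactone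
Product: 5 7-bromo-5-methyl-5-vinyl-2-oxabicyclo[2.2.2]oct-7-en-3-one
Conditions: Bu3SnH (1.2 equiv, 0.5 M), AIBN (cat.), benzene, 80 °C
Reagents that add atoms: none
Why: radical hydrodebromination, in which the tertiary α-acyl C–Br bond is abstracted much faster than the alkenyl C–Br bond, the bridgehead radical can only be quenched with retention, and the high stannane concentration should outrun 3-exo attack on the vinyl group.

Step 4
Reactants: 5 the monobromo lactone
Product: 7 2-bromo-5-methyl-4-[3-(trimethylsilyl)prop-1-en-2-yl]-5-vinylcyclohex-2-en-1-ol (OH and the C4 side chain and the 5-methyl group all cis), via bis(silylmethyl) carbinol 6 (not isolated)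
Conditions: Me3SiCH2MgCl (5 equiv), CeCl3 (5 equiv), THF, −78 °C to rt; aq NH4Cl; then silica gel, CH2Cl2, rt
Reagents that add atoms: (trimethylsilyl)methylmagnesium chloride, C[Si](C)(C)C[Mg]Cl
Why: cerium-mediated double addition of the silylmethyl reagent to the strained lactone and Peterson elimination (Bunnelle allylsilane synthesis) turn the bridge carbonyl C4 into the 2-(silylmethyl)allyl group and free C8–OH, while the weakly basic cerium reagent should not enolise the intermediate ketone at C5.

Step 5
Reactants: 7 the allylsilane alcohol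
Product: 8 triethylsilyl ether of 7
Conditions: Et3SiCl, imidazole, CH2Cl2, 0 °C
Reagents that add atoms: chlorotriethylsilane, CC[Si](Cl)(CC)CC
Why: standard silylation of the secondary allylic alcohol, which protects C8–OH from the base and triflating agent of step 8 with a group that can later be removed without harm to the allylsilane.

Step 6
Reactants: 8 the silyl ether
Product: 10 1-{4-methyl-6-(triethylsilyloxy)-3-[3-(trimethylsilyl)prop-1-en-2-yl]-4-vinylcyclohex-1-en-1-yl}ethan-1-one, via 1-ethoxyvinyl diene 9 (not isolated)
Conditions: tributyl(1-ethoxyvinyl)stannane (1.5 equiv), Pd(PPh3)4 (5 mol %), toluene, 100 °C; then PPTS, acetone–H2O, 0 °C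
Reagents that add atoms: tributyl(1-ethoxyvinyl)stannane, CCCC[Sn](CCCC)(CCCC)C(=C)OCC; water, O
Why: Stille coupling of the alkenyl bromide with the acetyl-anion equivalent and mild hydrolysis of the dienyl ether give the C7-acetyl enone (C11 and C13 in place) under conditions that the allylsilane and silyl ether should survive.

Step 7
Reactants: 10 the acetyl enone
Product: 11 1-{4-methyl-2-(4,4,5,5-tetramethyl-1,3,2-dioxaborolan-2-yl)-6-(triethylsilyloxy)-3-[3-(trimethylsilyl)prop-1-en-2-yl]-4-vinylcyclohexyl}ethan-1-one (boron trans to acetyl and to the C5 side chain)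
Conditions: CuCl (10 mol %), 1,3-bis(2,4,6-trimethylphenyl)imidazolium chloride (10 mol %), NaOtBu (15 mol %), B2pin2 (1.3 equiv), MeOH (2 equiv), THF, 0 °C to rt
Reagents that add atoms: bis(pinacolato)diboron, CC1(C)OB(OC1(C)C)B1OC(C)(C)C(C)(C)O1
Why: copper-catalysed conjugate borylation of the enone should deliver boron to C6 from the face opposite the C5 side chain and the pseudo-axial C8 silyloxy group, and protonation at C7 from the same axial direction (net syn addition of B and H) should place the acetyl group trans to boron.

Step 8
Reactants: 11 the β-boryl ketone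
Product: 13 enol triflate of 11 (1-substituted vinyl trifluoromethanesulfonate), via potassium enolate 12 (not isolated)
Conditions: KN(SiMe3)2 (1.1 equiv), THF, −78 °C; then PhNTf2 (1.2 equiv), −78 to −40 °C
Reagents that add atoms: N-phenylbis(trifluoromethanesulfonimide), O=S(=O)(N(c1ccccc1)S(=O)(=O)C(F)(F)F)C(F)(F)F
Why: kinetic deprotonation of the methyl ketone at the methyl group and O-triflation give the 1,1-disubstituted enol triflate without enolising C7, which also avoids β-elimination of the C6 or C8 substituent.

Step 9
Reactants: 13 the boryl enol triflate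
Product: 14 hydroxy enol triflate (C6–OH trans to the C7 side chain)
Conditions: NaBO3·4H2O (5 equiv), THF–H2O, 0 °C to rt
Reagents that add atoms: sodium perborate (used as the tetrahydrate), [Na+].[O-]OB=O
Why: perborate oxidation of the secondary alkylboronate proceeds by 1,2-migration with retention and is mild enough for the enol triflate, giving the C6 alcohol with the lactone oxygen in its final configuration.

Step 10
Reactants: 14 the hydroxy enol triflate
Product: 15 6-methyl-3-methylene-4-(triethylsilyloxy)-7-[3-(trimethylsilyl)prop-1-en-2-yl]-6-vinylhexahydro-1-benzofuran-2(3H)-one (trans-fused)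
Conditions: Pd(PPh3)4 (10 mol %), CO (1 atm), Et3N (2 equiv), LiCl, MeCN, 60 °C
Reagents that add atoms: carbon monoxide, [C-]#[O+]
Why: oxidative addition into the enol triflate, CO insertion and capture of the acylpalladium by the neighbouring C6 hydroxyl (carbonylative lactonisation of hydroxy vinyl triflates) should close the trans-fused α-methylene γ-lactone directly, with C12 from CO.

Step 11
Reactants: 15 the silyl-protected lactone
Product: 16 4-hydroxy analogue of 15 (C8–OH still on the face of the C10 methyl group)
Conditions: HF·pyridine, pyridine, THF, 0 °C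
Reagents that add atoms: none
Why: buffered fluoride cleavage of the triethylsilyl ether should leave the allylsilane, the methylene lactone and the alkenes untouched.

Step 12
Reactants: 17 methyl (R)-3-hydroxy-2-methylpropanoate
Product: 18 methyl (R)-3-(tert-butyldimethylsilyloxy)-2-methylpropanoate
Conditions: TBSCl, imidazole, CH2Cl2, 0 °C to rt
Reagents that add atoms: tert-butyldimethylsilyl chloride, CC(C)(C)[Si](C)(C)Cl
Why: routine silylation of the primary alcohol of the Roche ester, which does not touch the bought stereocentre.

Step 13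
Reactants: 18 the silyl-protected Roche ester
Product: 19 (R)-3-(tert-butyldimethylsilyloxy)-2-methylpropanoic acid
Conditions: LiOH, THF–H2O, 0 °C; aq HCl work-up to pH 3
Reagents that add atoms: lithium hydroxide, [Li+].[OH-]
Why: cold saponification of the methyl ester is standard for this building block and should proceed without epimerisation or β-elimination.

Step 14
Reactants: 16 the C8 alcohol; 19 the protected Roche acid
Product: 20 C8-inverted ester: the (R)-3-(tert-butyldimethylsilyloxy)-2-methylpropanoate of the C8 epimer of 16
Conditions: PPh3 (2 equiv), DIAD (2 equiv), toluene, 0 °C (betaine preformed); then 19 (2 equiv) and 16, 0 °C to rt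
Reagents that add atoms: none
Why: Mitsunobu esterification, in which the carboxylate displaces the axial C8 oxyphosphonium group from the unhindered opposite face, inverts C8 to the equatorial configuration of the target and attaches the side chain in the same step; preforming the betaine keeps free phosphine away from the methylene lactone.

Step 15
Reactants: 20 the protected ester
Product: 22 target CNP0133858.1, via epoxysilane 21 (not isolated)
Conditions: mCPBA (1.1 equiv), NaHCO3, CH2Cl2, 0 °C; then HF·pyridine, THF, 0 °C to rt
Reagents that add atoms: 3-chloroperoxybenzoic acid, OOC(=O)c1cccc(Cl)c1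
Why: peracid epoxidation should be selective for the electron-rich allylsilane over the monosubstituted vinyl group and the electron-poor methylene lactone, and the epoxysilane opens with loss of silicon to the 2-(hydroxymethyl)vinyl group (allylsilane-to-allylic-alcohol transposition) while the same fluoride source removes the TBS ether.

**Compound list**

1 | 3,5-dibromo-2H-pyran-2-one | O=C1OC=C(Br)C=C1Br | starting material
2 | methacrolein | CC(=C)C=O | starting material
3 | 4,7-dibromo-5-methyl-3-oxo-2-oxabicyclo[2.2.2]oct-7-ene-5-carbaldehyde (formyl anti to the lactone bridge) | O=C[C@]1(C)C[C@H]2OC(=O)[C@]1(Br)C=C2Br | intermediate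
4 | 4,7-dibromo-5-methyl-5-vinyl-2-oxabicyclo[2.2.2]oct-7-en-3-one | C=C[C@]1(C)C[C@H]2OC(=O)[C@]1(Br)C=C2Br | intermediate
5 | 7-bromo-5-methyl-5-vinyl-2-oxabicyclo[2.2.2]oct-7-en-3-one | C=C[C@]1(C)C[C@H]2OC(=O)[C@@H]1C=C2Br | intermediate
6 | 2-(5-bromo-4-hydroxy-2-methyl-2-vinylcyclohex-5-en-1-yl)-1,3-bis(trimethylsilyl)propan-2-ol | C=C[C@]1(C)C[C@@H](O)C(Br)=C[C@H]1C(O)(C[Si](C)(C)C)C[Si](C)(C)C | intermediate
7 | 2-bromo-5-methyl-4-[3-(trimethylsilyl)prop-1-en-2-yl]-5-vinylcyclohex-2-en-1-ol | C=C[C@]1(C)C[C@@H](O)C(Br)=C[C@H]1C(=C)C[Si](C)(C)C | intermediate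
8 | triethylsilyl ether of 7 | C=C[C@]1(C)C[C@@H](O[Si](CC)(CC)CC)C(Br)=C[C@H]1C(=C)C[Si](C)(C)C | intermediate
9 | 2-(1-ethoxyvinyl) analogue of 8 | C=C[C@]1(C)C[C@@H](O[Si](CC)(CC)CC)C(C(=C)OCC)=C[C@H]1C(=C)C[Si](C)(C)C | intermediate
10 | 1-{4-methyl-6-(triethylsilyloxy)-3-[3-(trimethylsilyl)prop-1-en-2-yl]-4-vinylcyclohex-1-en-1-yl}ethan-1-one | C=C[C@]1(C)C[C@@H](O[Si](CC)(CC)CC)C(C(C)=O)=C[C@H]1C(=C)C[Si](C)(C)C | intermediate
11 | β-boryl ketone (boron on C6, acetyl on C7, trans) | C=C[C@]1(C)C[C@@H](O[Si](CC)(CC)CC)[C@@H](C(C)=O)[C@H](B2OC(C)(C)C(C)(C)O2)[C@H]1C(=C)C[Si](C)(C)C | intermediate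
12 | potassium enolate of 11 (methyl side) | C=C[C@]1(C)C[C@@H](O[Si](CC)(CC)CC)[C@@H](C(=C)[O-])[C@H](B2OC(C)(C)C(C)(C)O2)[C@H]1C(=C)C[Si](C)(C)C.[K+] | intermediate
13 | enol triflate of 11 | C=C[C@]1(C)C[C@@H](O[Si](CC)(CC)CC)[C@@H](C(=C)OS(=O)(=O)C(F)(F)F)[C@H](B2OC(C)(C)C(C)(C)O2)[C@H]1C(=C)C[Si](C)(C)C | intermediate
14 | hydroxy enol triflate | C=C[C@]1(C)C[C@@H](O[Si](CC)(CC)CC)[C@@H](C(=C)OS(=O)(=O)C(F)(F)F)[C@H](O)[C@H]1C(=C)C[Si](C)(C)C | intermediate
15 | 6-methyl-3-methylene-4-(triethylsilyloxy)-7-[3-(trimethylsilyl)prop-1-en-2-yl]-6-vinylhexahydro-1-benzofuran-2(3H)-one | C=C[C@]1(C)C[C@@H](O[Si](CC)(CC)CC)[C@H]2C(=C)C(=O)O[C@@H]2[C@H]1C(=C)C[Si](C)(C)C | intermediate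
16 | 4-hydroxy-6-methyl-3-methylene-7-[3-(trimethylsilyl)prop-1-en-2-yl]-6-vinylhexahydro-1-benzofuran-2(3H)-one | C=C[C@]1(C)C[C@@H](O)[C@H]2C(=C)C(=O)O[C@@H]2[C@H]1C(=C)C[Si](C)(C)C | intermediate
17 | methyl (R)-3-hydroxy-2-methylpropanoate | COC(=O)[C@H](C)CO | starting material
18 | methyl (R)-3-(tert-butyldimethylsilyloxy)-2-methylpropanoate | COC(=O)[C@H](C)CO[Si](C)(C)C(C)(C)C | intermediate
19 | (R)-3-(tert-butyldimethylsilyloxy)-2-methylpropanoic acid | OC(=O)[C@H](C)CO[Si](C)(C)C(C)(C)C | intermediate
20 | C8-inverted silyl-protected ester (allylsilane) | C=C[C@]1(C)C[C@H](OC(=O)[C@H](C)CO[Si](C)(C)C(C)(C)C)[C@H]2C(=C)C(=O)O[C@@H]2[C@H]1C(=C)C[Si](C)(C)C | intermediate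
21 | epoxysilane of 20 (epimers at the epoxide carbon) | C=C[C@]1(C)C[C@H](OC(=O)[C@H](C)CO[Si](C)(C)C(C)(C)C)[C@H]2C(=C)C(=O)O[C@@H]2[C@H]1C3(CO3)C[Si](C)(C)C | intermediate
22 | CNP0133858.1: 7-(3-hydroxyprop-1-en-2-yl)-6-methyl-3-methylene-2-oxo-6-vinyloctahydro-1-benzofuran-4-yl (R)-3-hydroxy-2-methylpropanoate | C=C[C@]1(C)C[C@H](OC(=O)[C@H](C)CO)[C@H]2C(=C)C(=O)O[C@@H]2[C@H]1C(=C)CO | target

**Step count and risks**

Total step count: 15. Longest linear sequence: 13 (steps 1 to 11, then 14 and 15).

Steps most likely to fail:

1. Step 1 (Proposed new method). The catalysed cycloaddition may be slow because pyrone or product binds the Lewis acid, or it may give poor endo or facial selectivity. The fallback sets out from 1 and 2 and uses the known thermal cycloaddition of bromopyrones with acceptor alkenes (toluene, 100 °C, sealed tube, BHT). This should give the endo adduct as a racemate, that is 3 together with its enantiomer F1. Resolution by preparative chromatography on a chiral stationary phase then returns to the route at 3.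

2. Step 14. The axial oxyphosphonium intermediate may undergo anti elimination toward C7 or C9, or the acid may be transferred with retention through an acyloxyphosphonium pathway. The fallback sets out from 16 and separates activation from displacement: Tf2O and pyridine in CH2Cl2 at −30 °C should give the C8 triflate F2, and the cesium salt of 19 (Cs2CO3, 18-crown-6, toluene, 0 °C to rt) should displace it with inversion in a Kellogg-type carboxylate substitution. This comes back to the route at 20.

3. Step 7. Boron delivery to the hindered C6 may be slow or poorly face-selective, the C7 centre may be scrambled by enolisation, or the C8 silyloxy group may be lost by β-elimination. The fallback sets out from 10 and replaces conjugate borylation by epoxidation and reductive opening. Weitz–Scheffer epoxidation (t-BuOOH, DBU, CH2Cl2) should give the epoxy ketone F3 with the epoxide anti to the C5 and C8 substituents. SmI2 in THF–MeOH at −90 °C should cleave the C7–O bond to the β-hydroxy ketone F4. Me3SiCl and Et3N should give the trimethylsilyl ether F5, and KN(SiMe3)2 with PhNTf2 its enol triflate F6. Citric acid in MeOH then removes the trimethylsilyl group, and the route is rejoined at 14.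

**Further compounds**

F1 | step 1 | enantiomer of 3 | O=C[C@@]1(C)C[C@@H]2OC(=O)[C@@]1(Br)C=C2Br
F2 | step 14 | C8 trifluoromethanesulfonate of 16 | C=C[C@]1(C)C[C@@H](OS(=O)(=O)C(F)(F)F)[C@H]2C(=C)C(=O)O[C@@H]2[C@H]1C(=C)C[Si](C)(C)C
F3 | step 7 | C6–C7 epoxy ketone from 10 | C=C[C@]1(C)C[C@@H](O[Si](CC)(CC)CC)[C@]2(C(C)=O)O[C@@H]2[C@H]1C(=C)C[Si](C)(C)C
F4 | step 7 | C6 β-hydroxy ketone | C=C[C@]1(C)C[C@@H](O[Si](CC)(CC)CC)[C@@H](C(C)=O)[C@H](O)[C@H]1C(=C)C[Si](C)(C)C
F5 | step 7 | trimethylsilyl ether of F4 | C=C[C@]1(C)C[C@@H](O[Si](CC)(CC)CC)[C@@H](C(C)=O)[C@H](O[Si](C)(C)C)[C@H]1C(=C)C[Si](C)(C)C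
F6 | step 7 | enol triflate of F5 | C=C[C@]1(C)C[C@@H](O[Si](CC)(CC)CC)[C@@H](C(=C)OS(=O)(=O)C(F)(F)F)[C@H](O[Si](C)(C)C)[C@H]1C(=C)C[Si](C)(C)C
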